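**Retrosynthetic overview**
1. Target 16 comes from diol 13 by O-methylation of both ring A phenols, LiAlH4 reduction of the side-chain ester and hydrogenolysis of the benzyl ether.
2. The strategy rests on ring A: its ether carbon C1 lies between the two methoxy-bearing carbons C2 and C6. Both C–O bonds (C2–O and C6–O) are traced back to C2–CHO and C6–CHO of dialdehyde 11 by a twofold Baeyer–Villiger oxygenation.
3. The same two formyl groups activate C1, so the diaryl ether O–C1 bond is disconnected by SNAr to fluorodialdehyde 5 and ring B phenol 10.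
4. Compound 5 comes from 1-fluoro-4-propylbenzene 1 by two fluorine-directed ortho-lithiation/formylation rounds. Compound 10 comes from 5-hydroxyvanillin 6 by 4-O-benzylation, Wittig olefination and conjugate reduction.
5. No ring is formed at any stage; both benzene rings are bought and only substituents are changed.

Key step: step 8

Remark on the chemistry: ring A is numbered with C1 as the carbon bearing the diaryl ether oxygen and C4 as the carbon bearing propyl. The target has no stereocentre, so no stereocontrol is needed; the E geometry of 9 is removed in step 6.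

**Step 1**
Reactants: 1 1-fluoro-4-propylbenzene
Product: 2 2-fluoro-5-propylbenzaldehyde
Conditions: sec-BuLi, TMEDA, THF, −78 °C; DMF, −78 °C to 0 °C; aq. HCl quench
Reagents that add atoms: N,N-dimethylformamide, CN(C)C=O
Why: Fluorine is the only strongly acidifying substituent, so directed ortho-metalation at −78 °C (cold enough to suppress aryne formation) removes the proton next to fluorine and DMF formylates the aryllithium.

**Step 2**
Reactants: 2 2-fluoro-5-propylbenzaldehyde
Product: 3 2-(dimethoxymethyl)-1-fluoro-4-propylbenzene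
Conditions: HC(OMe)3, MeOH, cat. TsOH·H2O, rt
Reagents that add atoms: trimethyl orthoformate, COC(OC)OC; methanol, CO
Why: Acid-catalysed acetalisation, with the orthoformate as water scavenger, masks the aldehyde against the organolithium of the next step.

**Step 3**
Reactants: 3 2-(dimethoxymethyl)-1-fluoro-4-propylbenzene
Product: 5 2-fluoro-5-propylbenzene-1,3-dicarbaldehyde, via 3-(dimethoxymethyl)-2-fluoro-5-propylbenzaldehyde 4 (not isolated)
Conditions: sec-BuLi, TMEDA, THF, −78 °C; DMF, −78 °C to 0 °C; then 2 M aq. HCl, THF, rt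
Reagents that add atoms: N,N-dimethylformamide, CN(C)C=O; water, O
Why: A second directed ortho-metalation takes the remaining proton next to fluorine (fluorine outranks the weakly directing acetal), DMF formylates it, and the acidic work-up hydrolyses the dimethyl acetal to the second aldehyde.

**Step 4**
Reactants: 6 3,4-dihydroxy-5-methoxybenzaldehyde (5-hydroxyvanillin)
Product: 7 4-(benzyloxy)-3-hydroxy-5-methoxybenzaldehyde
Conditions: BnBr (1.05 equiv), Li2CO3, DMF, 45 °C
Reagents that add atoms: benzyl bromide, BrCc1ccccc1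
Why: The 4-OH is para to the formyl group and therefore the more acidic phenol, so the weak base Li2CO3 ionises it preferentially and the Williamson etherification with one equivalent of benzyl bromide should occur there.

**Step 5**
Reactants: 7 4-(benzyloxy)-3-hydroxy-5-methoxybenzaldehyde; 8 methyl (triphenylphosphoranylidene)acetate
Product: 9 methyl (E)-3-[4-(benzyloxy)-3-hydroxy-5-methoxyphenyl]prop-2-enoate
Conditions: 8 (1.4 equiv), toluene, 80 °C
Reagents that add atoms: none
Why: Wittig olefination with a stabilised ylide tolerates the free meta phenol and should give the E cinnamate.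

**Step 6**
Reactants: 9 methyl (E)-3-[4-(benzyloxy)-3-hydroxy-5-methoxyphenyl]prop-2-enoate
Product: 10 methyl 3-[4-(benzyloxy)-3-hydroxy-5-methoxyphenyl]propanoate
Conditions: cat. NiCl2·6H2O, NaBH4, MeOH, 0 °C
Reagents that add atoms: none
Why: Nickel boride formed in the flask carries out the conjugate reduction of the cinnamate C=C and, unlike Pd/C with H2, does not cleave the benzyl ether or reduce the ester.

**Step 7**
Reactants: 5 2-fluoro-5-propylbenzene-1,3-dicarbaldehyde; 10 methyl 3-[4-(benzyloxy)-3-hydroxy-5-methoxyphenyl]propanoate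
Product: 11 methyl 3-[4-(benzyloxy)-3-(2,6-diformyl-4-propylphenoxy)-5-methoxyphenyl]propanoate
Conditions: K2CO3, DMF, 60 °C, N2
Reagents that add atoms: none
Why: Nucleophilic aromatic substitution (SNAr): the fluoride lies between two ortho formyl groups that stabilise the Meisenheimer adduct, so the potassium phenoxide of 10 should displace it under mild anhydrous conditions that spare the methyl ester.

**Step 8**
Reactants: 11 methyl 3-[4-(benzyloxy)-3-(2,6-diformyl-4-propylphenoxy)-5-methoxyphenyl]propanoate
Product: 13 methyl 3-[4-(benzyloxy)-3-(2,6-dihydroxy-4-propylphenoxy)-5-methoxyphenyl]propanoate, via ring A bis-formate 12 (not isolated)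
Conditions: mCPBA (3 equiv), CH2Cl2, 0 °C to rt; then K2CO3, MeOH, rt, N2
Reagents that add atoms: 3-chloroperbenzoic acid, OOC(=O)c1cccc(Cl)c1
Why: The peracid adds to each formyl group to give a Criegee adduct, from which the ring A carbon (C2, then C6) migrates from carbon to oxygen with loss of 3-chlorobenzoate, and the two aryl formates are then cleaved by K2CO3-mediated methanolysis. The closest known reaction type is the Baeyer–Villiger (Dakin-type) oxidation of ortho-alkoxy- and ortho-aryloxybenzaldehydes with peracids to aryl formates and then phenols. No ring is closed and no stereocentre is formed; the step makes the C2–O and C6–O bonds of ring A in one operation. The selectivity needed is aryl over hydride migration at both aldehydes (hydride migration would give carboxylic acids), and it is secured by the C1 aryloxy oxygen, whose lone pair donates into the ortho migrating carbon. The benzyl ether, the ester and the alkyl chains offer no site for the peracid, and ring B, although electron-rich, should not be hydroxylated by mCPBA in the absence of strong acid. The methyl ester survives the methanolysis because exchange with methanol is degenerate.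

**Step 9**
Reactants: 13 methyl 3-[4-(benzyloxy)-3-(2,6-dihydroxy-4-propylphenoxy)-5-methoxyphenyl]propanoate
Product: 14 methyl 3-[4-(benzyloxy)-3-(2,6-dimethoxy-4-propylphenoxy)-5-methoxyphenyl]propanoate
Conditions: MeI, K2CO3, acetone, reflux
Reagents that add atoms: iodomethane, CI
Why: Williamson O-methylation of both phenoxides; K2CO3 is too weak to enolise the ester and the benzyl ether is inert.

**Step 10**
Reactants: 14 methyl 3-[4-(benzyloxy)-3-(2,6-dimethoxy-4-propylphenoxy)-5-methoxyphenyl]propanoate
Product: 15 3-[4-(benzyloxy)-3-(2,6-dimethoxy-4-propylphenoxy)-5-methoxyphenyl]propan-1-ol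
Conditions: LiAlH4, THF, 0 °C; Fieser work-up
Reagents that add atoms: none
Why: Hydride reduction of the methyl ester gives the primary alcohol, while the aryl, methyl and benzyl ethers are not touched.

**Step 11**
Reactants: 15 3-[4-(benzyloxy)-3-(2,6-dimethoxy-4-propylphenoxy)-5-methoxyphenyl]propan-1-ol
Product: 16 2-(2,6-dimethoxy-4-propylphenoxy)-4-(3-hydroxypropyl)-6-methoxyphenol (target)
Conditions: H2 (1 atm), 10% Pd/C, EtOAc/MeOH, rt
Reagents that add atoms: none
Why: Catalytic hydrogenolysis cleaves the benzyl aryl ether only; the diaryl ether, the methyl ethers and the primary alcohol are stable under these conditions.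

**Compound list**
1 | 1-fluoro-4-propylbenzene | CCCc1ccc(F)cc1 | starting material
2 | 2-fluoro-5-propylbenzaldehyde | CCCc1ccc(F)c(C=O)c1 | intermediate
3 | 2-(dimethoxymethyl)-1-fluoro-4-propylbenzene | CCCc1ccc(F)c(C(OC)OC)c1 | intermediate
4 | 3-(dimethoxymethyl)-2-fluoro-5-propylbenzaldehyde (not isolated) | CCCc1cc(C=O)c(F)c(C(OC)OC)c1 | intermediate
5 | 2-fluoro-5-propylbenzene-1,3-dicarbaldehyde | CCCc1cc(C=O)c(F)c(C=O)c1 | intermediate
6 | 3,4-dihydroxy-5-methoxybenzaldehyde (5-hydroxyvanillin) | COc1cc(C=O)cc(O)c1O | starting material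
7 | 4-(benzyloxy)-3-hydroxy-5-methoxybenzaldehyde | COc1cc(C=O)cc(O)c1OCc1ccccc1 | intermediate
8 | methyl (triphenylphosphoranylidene)acetate | COC(=O)C=P(c1ccccc1)(c1ccccc1)c1ccccc1 | starting material
9 | methyl (E)-3-[4-(benzyloxy)-3-hydroxy-5-methoxyphenyl]prop-2-enoate | COC(=O)/C=C/c1cc(O)c(OCc2ccccc2)c(OC)c1 | intermediate
10 | methyl 3-[4-(benzyloxy)-3-hydroxy-5-methoxyphenyl]propanoate | COC(=O)CCc1cc(O)c(OCc2ccccc2)c(OC)c1 | intermediate
11 | methyl 3-[4-(benzyloxy)-3-(2,6-diformyl-4-propylphenoxy)-5-methoxyphenyl]propanoate | CCCc1cc(C=O)c(Oc2cc(CCC(=O)OC)cc(OC)c2OCc2ccccc2)c(C=O)c1 | intermediate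
12 | methyl 3-[4-(benzyloxy)-3-[2,6-bis(formyloxy)-4-propylphenoxy]-5-methoxyphenyl]propanoate (ring A bis-formate, not isolated) | CCCc1cc(OC=O)c(Oc2cc(CCC(=O)OC)cc(OC)c2OCc2ccccc2)c(OC=O)c1 | intermediate
13 | methyl 3-[4-(benzyloxy)-3-(2,6-dihydroxy-4-propylphenoxy)-5-methoxyphenyl]propanoate | CCCc1cc(O)c(Oc2cc(CCC(=O)OC)cc(OC)c2OCc2ccccc2)c(O)c1 | intermediate
14 | methyl 3-[4-(benzyloxy)-3-(2,6-dimethoxy-4-propylphenoxy)-5-methoxyphenyl]propanoate | CCCc1cc(OC)c(Oc2cc(CCC(=O)OC)cc(OC)c2OCc2ccccc2)c(OC)c1 | intermediate
15 | 3-[4-(benzyloxy)-3-(2,6-dimethoxy-4-propylphenoxy)-5-methoxyphenyl]propan-1-ol | CCCc1cc(OC)c(Oc2cc(CCCO)cc(OC)c2OCc2ccccc2)c(OC)c1 | intermediate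
16 | 2-(2,6-dimethoxy-4-propylphenoxy)-4-(3-hydroxypropyl)-6-methoxyphenol | CCCc1cc(OC)c(Oc2cc(CCCO)cc(OC)c2O)c(OC)c1 | target

**Step count**
Total: 11 steps. Longest linear sequence: 8 steps (steps 1, 2, 3, 7, 8, 9, 10, 11; the branch through steps 4, 5, 6 is equally long).

**Steps most likely to fail**

Step 8 (twofold Baeyer–Villiger oxygenation). The second aryl migration may stall after the first, and prolonged exposure to excess peracid may then degrade the electron-rich ring B or let hydride migration compete. The fallback runs the two oxygenations one at a time; it sets out from 11 and comes back to the route at 14. About one equivalent of mCPBA in CH2Cl2 at 0 °C should give mainly the mono-formate methyl 3-[4-(benzyloxy)-3-[2-formyl-6-(formyloxy)-4-propylphenoxy]-5-methoxyphenyl]propanoate F1, with unchanged 11 recycled. K2CO3 in MeOH should free the phenol methyl 3-[4-(benzyloxy)-3-(2-formyl-6-hydroxy-4-propylphenoxy)-5-methoxyphenyl]propanoate F2, and MeI/K2CO3 should give the methyl ether methyl 3-[4-(benzyloxy)-3-(2-formyl-6-methoxy-4-propylphenoxy)-5-methoxyphenyl]propanoate F3. The second mCPBA oxidation then runs on a ring that carries a methoxy group in place of the formyl or formyloxy acceptor and should give the formate methyl 3-[4-(benzyloxy)-3-[2-(formyloxy)-6-methoxy-4-propylphenoxy]-5-methoxyphenyl]propanoate F4. Methanolysis should give the phenol methyl 3-[4-(benzyloxy)-3-(2-hydroxy-6-methoxy-4-propylphenoxy)-5-methoxyphenyl]propanoate F5, and a final MeI/K2CO3 methylation gives 14.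

Step 3 (second ortho-lithiation/formylation). Metalation may be diverted to the position next to the acetal or to the benzylic carbon of the propyl group, the lithiated fluoroarene may eliminate to an aryne, or the acetal may hydrolyse incompletely. The fallback avoids organolithium chemistry on ring A and installs propyl last; it sets out from phenol 10 and comes back to the route at 11. Purchased 5-bromo-2-fluoro-1,3-dimethylbenzene F6 is brominated at both methyl groups (NBS in excess, AIBN, PhCF3, reflux) to 5-bromo-1,3-bis(dibromomethyl)-2-fluorobenzene F7. Hydrolysis with AgNO3 in aqueous acetone should give 5-bromo-2-fluorobenzene-1,3-dicarbaldehyde F8. SNAr with 10 (K2CO3, DMF) should give methyl 3-[4-(benzyloxy)-3-(4-bromo-2,6-diformylphenoxy)-5-methoxyphenyl]propanoate F9. Suzuki–Miyaura coupling with propylboronic acid (Pd(OAc)2, SPhos, K3PO4, toluene/H2O, 90 °C) then gives 11.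

Step 4 (regioselective mono-benzylation). Alkylation may occur at the 3-OH as well, or at both phenols, since the selectivity depends only on the acidity difference between the two hydroxyls. The fallback fixes the oxygen pattern with a halogen placeholder; it replaces 6 as the point of departure by purchased 3-bromo-4-hydroxy-5-methoxybenzaldehyde (5-bromovanillin) F10 and comes back to the route at 7. Benzylation of the only phenol (BnBr, K2CO3, DMF) should give 4-(benzyloxy)-3-bromo-5-methoxybenzaldehyde F11. Miyaura borylation (bis(pinacolato)diboron, Pd(dppf)Cl2, KOAc, dioxane, 90 °C) should give 4-(benzyloxy)-3-methoxy-5-(4,4,5,5-tetramethyl-1,3,2-dioxaborolan-2-yl)benzaldehyde F12. Mild oxidation of the C–B bond (NaBO3·4H2O, THF/H2O, rt) then gives 7.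

**Further compounds**
F1 | step 8 | methyl 3-[4-(benzyloxy)-3-[2-formyl-6-(formyloxy)-4-propylphenoxy]-5-methoxyphenyl]propanoate | CCCc1cc(C=O)c(Oc2cc(CCC(=O)OC)cc(OC)c2OCc2ccccc2)c(OC=O)c1
F2 | step 8 | methyl 3-[4-(benzyloxy)-3-(2-formyl-6-hydroxy-4-propylphenoxy)-5-methoxyphenyl]propanoate | CCCc1cc(C=O)c(Oc2cc(CCC(=O)OC)cc(OC)c2OCc2ccccc2)c(O)c1
F3 | step 8 | methyl 3-[4-(benzyloxy)-3-(2-formyl-6-methoxy-4-propylphenoxy)-5-methoxyphenyl]propanoate | CCCc1cc(C=O)c(Oc2cc(CCC(=O)OC)cc(OC)c2OCc2ccccc2)c(OC)c1
F4 | step 8 | methyl 3-[4-(benzyloxy)-3-[2-(formyloxy)-6-methoxy-4-propylphenoxy]-5-methoxyphenyl]propanoate | CCCc1cc(OC=O)c(Oc2cc(CCC(=O)OC)cc(OC)c2OCc2ccccc2)c(OC)c1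
F5 | step 8 | methyl 3-[4-(benzyloxy)-3-(2-hydroxy-6-methoxy-4-propylphenoxy)-5-methoxyphenyl]propanoate | CCCc1cc(O)c(Oc2cc(CCC(=O)OC)cc(OC)c2OCc2ccccc2)c(OC)c1
F6 | step 3 | 5-bromo-2-fluoro-1,3-dimethylbenzene (purchased) | Cc1cc(Br)cc(C)c1F
F7 | step 3 | 5-bromo-1,3-bis(dibromomethyl)-2-fluorobenzene | Fc1c(C(Br)Br)cc(Br)cc1C(Br)Br
F8 | step 3 | 5-bromo-2-fluorobenzene-1,3-dicarbaldehyde | O=Cc1cc(Br)cc(C=O)c1F
F9 | step 3 | methyl 3-[4-(benzyloxy)-3-(4-bromo-2,6-diformylphenoxy)-5-methoxyphenyl]propanoate | COC(=O)CCc1cc(OC)c(OCc2ccccc2)c(Oc2c(C=O)cc(Br)cc2C=O)c1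
F10 | step 4 | 3-bromo-4-hydroxy-5-methoxybenzaldehyde (5-bromovanillin, purchased) | COc1cc(C=O)cc(Br)c1O
F11 | step 4 | 4-(benzyloxy)-3-bromo-5-methoxybenzaldehyde | COc1cc(C=O)cc(Br)c1OCc1ccccc1
F12 | step 4 | 4-(benzyloxy)-3-methoxy-5-(4,4,5,5-tetramethyl-1,3,2-dioxaborolan-2-yl)benzaldehyde | COc1cc(C=O)cc(B2OC(C)(C)C(C)(C)O2)c1OCc1ccccc1
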